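## Analysis of the target

Compound 30 joins three units at one spiro ketal carbon: ring A (a 6,7-dihydro-2H-chromene-5,8-dione with a fused 2,2-dimethylpyran and a prenyl group), a six-membered 1,3-dioxin-4-one (an acylal), and a cage in which a bicyclo[2.2.2]octenone is bridged by a tetrahydrofuran. Cage atoms are numbered as in 4-oxatricyclo[4.3.1.0(3,7)]dec-8-en-2-one: C-1 hydroxylated bridgehead, C-2 ketone, C-3 prenylated ether carbon, O-4, C-5 CMe2, C-6 methine, C-7 oxygenated bridgehead, C-8 (carboxyl-bearing) and C-9 alkene carbons, C-10 CH2.

There are six stereocentres. C-1, C-3, C-6 and C-7 are locked relative to one another by the cage, so only their absolute sense is open. The spiro carbon and the neighbouring prenyl methine of ring A can both equilibrate, by retro-addition and by enolisation.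

The acylal is labile to base and nucleophiles, the bridgehead alpha-ketol can undergo acyloin shift, and the two prenyl groups and the chromene alkene exclude strong acid and unselective oxidants.

The difficulty lies in five contiguous fully substituted carbons (C-1, C-2, C-3, C-7, C-8), a quaternary ether carbon that cannot be enolised once the cage exists, and a ketal that must be closed with a tertiary bridgehead hydroxyl.

The strategy rests on a ten-carbon fragment: the ring C-7, C-8, C-9, C-1, C-10, C-6, the carboxyl carbon on C-8 and the CMe2 group C-5. These are the ten carbons of car-3-en-2-one (3), if the cyclopropane bond between CMe2 and the future C-10 is replaced by the bond from CMe2 to O-4.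

## Retrosynthetic reasoning

**30 to 22 and 28.** Both C–O bonds at the spiro carbon are cut. This separates the hydroxy acid 22 from the hydroxyquinone 28, whose enol carbon is at the ketone oxidation level that the ketal needs. The forward reaction must first acylate the acidic hydroxyl of 28 (acyloxyquinone 29) and then add the C-7 hydroxyl to the acyloxy-bearing quinone carbon. Both ring A centres are left to equilibration.

**28 to 27, 26, 24 and 23.** The prenyl C–C bond of 28 is cut back to 27 and 19, since a hydroxyquinone is C-nucleophilic only at the carbon between the enol and the carbonyl. The pyran of 27 comes from 24 and the enal 25 by condensation and oxa-electrocyclisation. Starting from the 2,6-dioxygenated quinone 23 places the remaining oxygen next to the carbonyl that flanks the pyran oxygen, as 30 requires.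

**22 to 21 to 20.** The C-1–C-2 bond is cut. C-2 is then an ester on C-3 and C-1 is the gamma carbon of the C-8 enoic acid, so the bridge closes by a vinylogous Dieckmann reaction of the acid dienediolate. The acid is used rather than its ester for two reasons: the strongly basic dianion makes the acylation irreversible, and no later saponification of a cage ketone prone to retro-Claisen cleavage is needed. The C-1 oxygen must be present as an ether (MOM, 21) that can neither migrate nor rearrange in the anion.

**20 to 18 and 19.** The prenyl–C-3 bond is cut. C-3 cannot be enolised in the cage (a bridgehead enolate), so the prenyl group must enter before the bridge, by alkylation of the beta-hydroxy ester polyanion of 18. The incoming group must take the convex face so that the ester stays over the carbocycle.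

**18 back to 10.** These are oxidation-state changes only, but their order is fixed by three constraints:
- The ketone of 10 is reduced and protected first (11, 12), so that no ketone enolate competes later.
- The side arm is taken to the methyl ester (13, 14, 15) before the vinylic methyl is oxidised (16, 17, 18), so that the two carboxyl groups end up differentiated as ester and free acid.
- The selenium-based methyl oxidation precedes the prenylation, because a prenyl group would be oxidised as well.

**10 to 9 (key disconnection).** The O-4–C-5 bond is cut and the cyclopropane bond C-5–C-10 re-formed. This reveals the cyclopropyl enone 9, in which the secondary hydroxyl is positioned for a five-membered closure on the CMe2 carbon. The cut is made here because it turns the tetrahydrofuran with its methine stereocentre into a carane skeleton available from the chiral pool. Forward, the acid-activated cyclopropyl ketone must open at the external bond and be captured by the secondary hydroxyl.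

**9 to 8, 7, 6, 5, 3 and 4.** The diol of 9 comes from syn-dihydroxylation of the exocyclic alkene of dienone 8 on the face away from the cyclopropane; this sets C-7 and puts the side chain on the cyclopropane face. The ring ketone of 8 comes from allylic oxidation of 7. The alkene comes from Peterson olefination of 3 with 4, followed by reduction and acylation (5, 6, 7), so that the alkene to be dihydroxylated is the electron-rich one.

**3 to 2 to 1.** The cyclopropane bond between CMe2 and the alpha' carbon is cut. Carenone 3 is the known cyclisation product of the hydrochloride 2 of (R)-carvone 1, whose stereocentre fixes the cyclopropane face and thereby every cage centre.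

## Alternatives that were turned down

**Alternative 1:** Here the acyl–oxygen bond of the dioxinone is traced to a Baeyer–Villiger insertion. A flavin monooxygenase (NADPH, O2) would oxidise the caged xanthone A2 between its carbonyl and ring A to give the seven-membered aryl ester A1.
- For: enzymatic oxygen transfer spares the three alkenes that a peracid would epoxidise, and the electron-rich aryl group is the natural migrating group. Xanthone cages of this family can be assembled very quickly, so on step count to the cage this plan is stronger than the chosen one.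
- Against: A1 is not 30. In 30 both oxygens sit on one sp3 carbon of a dearomatised ring A, so A1 would still need ester cleavage, oxidation to the quinone level and re-closure. A2 already needs the unusual C-1 hydroxyl. Acceptance of a bulky, doubly conjugated ketone by an enzyme cannot be argued from structure and would rest on screening.
- The chosen strategy offers absolute configuration by purely chemical relay and a ring A partner already at the right oxidation state.

**Alternative 2:** The C-6–C-7 bond and the O-4–C-5 bond are cut together. A Lewis acid chelated between the ester and the adjacent ketone of the cyclohexenedione A4 would trigger a Prins attack of the prenyl alkene, and the tertiary cation would be trapped by the neighbouring hydroxyl to give A3.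
- For: two rings and two bonds form in one operation, which is more complexity per step than the chosen key step offers.
- Against: A4 carries two tertiary carbinol centres that must be trans and enantiopure with no chiral-pool handle. The ketone to be attacked is flanked by a quaternary carbinol and competes with a second ketone. Proton loss to an isopropenyl group and acyloin shifts of the alpha-ketols are open under Lewis acid. The allyl group must still be converted to prenyl.
- The chosen strategy forms only one bond in its key step, but with regiochemistry fixed by orbital overlap and cation stability, and with stereochemistry inherited from carvone.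

**Alternative 3:** The C-1–C-2 bond is cut in the opposite polarity. An N-heterocyclic carbene would turn the formyl group of A6 into an acyl anion equivalent that adds to the enone carbonyl, giving the alpha-ketol A5.
- For: the step is catalytic and redox-neutral and gives the C-1 hydroxyl and C-2 ketone directly. On this point it is better than the reduction, protection, Dieckmann closure and deprotection of the chosen route.
- Against: the aldehyde sits on a quaternary alpha-alkoxy carbon, where Breslow intermediates form slowly. Benzoin addition to a ketone is reversible, and the product is a strained cage. The carboxyl carbon is left as an acetonide-protected alcohol, to be oxidised with a prenyl group present. The plan does not say how A6, with its cis-fused tetrahydrofuran and quaternary centre, is obtained in one absolute configuration.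
- The chosen strategy supplies exactly that front end, and closes its last bridge with a thermodynamic driving force (dienediolate to alkoxide).

Key step: step 8

Remark on the chemistry (assumption): the configurations at the spiro ketal carbon and at the adjacent prenyl methine of ring A are taken to be those that the reversible ring closure of step 23 reaches under equilibration. The carbinol configuration drawn for 11 to 20 is the expected major one and is erased in step 17.

## Route

Step 1
Reactants: 1 (R)-(−)-carvone
Product: 2 carvone hydrochloride, (5R)-5-(2-chloropropan-2-yl)-2-methylcyclohex-2-en-1-one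
Conditions: HCl (g), AcOH, 0 °C
Reagents that add atoms: hydrogen chloride, Cl
Why: Markovnikov hydrochlorination of the isopropenyl group; the electron-poor enone alkene is left alone and the stereocentre is not touched.

Step 2
Reactants: 2 carvone hydrochloride
Product: 3 (1S,6R)-car-3-en-2-one
Conditions: KOt-Bu, THF, −10 °C, short contact; cold aq. NH4Cl
Reagents that add atoms: none
Why: Intramolecular enolate alkylation (3-exo-tet) of the alpha' enolate on the tertiary chloride, the classical route from carvone hydrohalides to carenone. The cis ring fusion is forced and the carvone centre fixes the cyclopropane face; cold, brief exposure avoids dienolate-mediated opening to eucarvone.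

Step 3
Reactants: 3 (1S,6R)-car-3-en-2-one; 4 ethyl (trimethylsilyl)acetate
Product: 5 ethyl (2E)-2-[(1S,6R)-3,7,7-trimethylbicyclo[4.1.0]hept-3-en-2-ylidene]acetate
Conditions: LiN(i-Pr)2, THF, −78 °C; add 3; −78 → 0 °C
Reagents that add atoms: none
Why: Peterson olefination; 1,2-addition at −78 °C is faster than gamma-deprotonation of the base-labile enone, and the basic syn-elimination avoids any cation at the cyclopropylcarbinyl carbon. The E isomer should prevail because the ester then avoids the ring methyl; the other geometry would converge later, as the side-chain centre is re-set in step 16.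

Step 4
Reactants: 5 dienoate
Product: 6 (2E)-2-[(1S,6R)-3,7,7-trimethylbicyclo[4.1.0]hept-3-en-2-ylidene]ethan-1-ol
Conditions: i-Bu2AlH, CH2Cl2, −78 °C; aq. potassium sodium tartrate
Reagents that add atoms: none
Why: 1,2-Reduction of a conjugated ester to the allylic alcohol; the non-acidic work-up protects the ionisable dienyl cyclopropylcarbinyl system.

Step 5
Reactants: 6 dienyl alcohol
Product: 7 (2E)-2-[(1S,6R)-3,7,7-trimethylbicyclo[4.1.0]hept-3-en-2-ylidene]ethyl 2,2-dimethylpropanoate
Conditions: PivCl, pyridine, DMAP (cat.), CH2Cl2, 0 °C
Reagents that add atoms: pivaloyl chloride, CC(C)(C)C(Cl)=O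
Why: Acylation of a primary allylic alcohol under buffered conditions; the bulky ester resists migration later.

Step 6
Reactants: 7 dienyl pivalate
Product: 8 (2E)-2-[(1S,6R)-3,7,7-trimethyl-5-oxobicyclo[4.1.0]hept-3-en-2-ylidene]ethyl 2,2-dimethylpropanoate
Conditions: CrO3, 3,5-dimethylpyrazole, CH2Cl2, −20 °C
Reagents that add atoms: chromium trioxide, O=[Cr](=O)=O
Why: Allylic oxidation of the only ring methylene, at the terminus of the diene, as in steroidal 3,5-dienes to dien-7-ones and in 3-carene to its 5-ketone. The methyl, the cyclopropyl C–H and the ester-deactivated CH2 react more slowly, and the medium is non-acidic.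

Step 7
Reactants: 8 dienone pivalate
Product: 9 (2S)-2-hydroxy-2-[(1S,2S,6R)-2-hydroxy-3,7,7-trimethyl-5-oxobicyclo[4.1.0]hept-3-en-2-yl]ethyl 2,2-dimethylpropanoate
Conditions: OsO4 (2 mol %), NMO, acetone/H2O, 0 °C → rt
Reagents that add atoms: N-methylmorpholine N-oxide, C[N+]1([O-])CCOCC1; water, O
Why: Upjohn dihydroxylation takes the distal, electron-richer alkene of the dienone. Syn addition occurs on the face opposite the gem-dimethylcyclopropane, which sets the tertiary carbinol and pushes the side chain onto the cyclopropane face; the E geometry fixes the secondary carbinol as S.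

Step 8
Reactants: 9 carenone diol pivalate
Product: 10 [(1S,3aR,7aS)-7a-hydroxy-3,3,7-trimethyl-5-oxo-1,3,3a,4,5,7a-hexahydro-2-benzofuran-1-yl]methyl 2,2-dimethylpropanoate
Conditions: Sc(OTf)3 (10 mol %), CH2Cl2, 0 °C → rt
Reagents that add atoms: none
Why: Sc(OTf)3 binds the enone oxygen and polarises the cyclopropyl ketone; the closest known reaction type is the acid-promoted homoconjugate opening of gem-dimethylcyclopropyl ketones by oxygen nucleophiles at the tertiary carbon. Of the two cyclopropane bonds at the carbon alpha to the ketone, the external one to CMe2 lies nearly parallel to the carbonyl pi system and leads to a tertiary cation, whereas the ring-fusion bond is poorly aligned and would give a secondary cation beside the carbinol carbon. The secondary hydroxyl, held on the cyclopropane face, attacks the CMe2 carbon opposite the breaking bond in a 5-exo-tet closure that forms the tetrahydrofuran, and the released enol tautomerises to the ring CH2. No stereocentre is created: the ring-fusion methine and both carbinol carbons keep their configuration, while the former carvone centre becomes the CH2 group and its information now sits in the methine bearing CMe2. The step needs external-bond cleavage and capture by the secondary rather than the tertiary hydroxyl; the tertiary hydroxyl could only close an oxetane, capture by the enol oxygen would require a bridgehead enol ether, and any isopropenyl product of proton loss re-enters through the same cation. Ionisation of the tertiary allylic alcohol is held back because its cation would be conjugated with the acid-bound enone.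

Step 9
Reactants: 10 tetrahydrofuran enone
Product: 11 [(1S,3aR,5S,7aS)-5,7a-dihydroxy-3,3,7-trimethyl-1,3,3a,4,5,7a-hexahydro-2-benzofuran-1-yl]methyl 2,2-dimethylpropanoate
Conditions: NaBH4, CeCl3·7H2O, MeOH, −78 °C
Reagents that add atoms: none
Why: Luche 1,2-reduction of the enone, hydride entering opposite the tetrahydrofuran ring. The new carbinol configuration is inconsequential, since this carbon becomes planar in step 17.

Step 10
Reactants: 11 allylic diol
Product: 12 [(1S,3aR,5S,7aS)-7a-hydroxy-5-(methoxymethoxy)-3,3,7-trimethyl-1,3,3a,4,5,7a-hexahydro-2-benzofuran-1-yl]methyl 2,2-dimethylpropanoate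
Conditions: MOMCl, i-Pr2NEt, CH2Cl2, 0 °C → rt
Reagents that add atoms: chloromethyl methyl ether, COCCl
Why: Selective acetalisation of the secondary over the tertiary hydroxyl. An acetal is chosen because it can neither migrate from oxygen to carbon nor rearrange in the carbanion of step 17.

Step 11
Reactants: 12 MOM ether pivalate
Product: 13 (1S,3aR,5S,7aS)-1-(hydroxymethyl)-5-(methoxymethoxy)-3,3,7-trimethyl-3,3a,4,5-tetrahydro-2-benzofuran-7a(1H)-ol
Conditions: i-Bu2AlH, CH2Cl2, −78 °C; aq. potassium sodium tartrate
Reagents that add atoms: none
Why: Reductive removal of the pivalate; no other reducible group is present.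

Step 12
Reactants: 13 diol
Product: 14 (1R,3aR,5S,7aS)-7a-hydroxy-5-(methoxymethoxy)-3,3,7-trimethyl-1,3,3a,4,5,7a-hexahydro-2-benzofuran-1-carboxylic acid
Conditions: TEMPO (cat.), PhI(OAc)2, MeCN/H2O, rt
Reagents that add atoms: water, O
Why: Oxoammonium oxidation of the primary alcohol through the aldehyde hydrate to the acid; the tertiary alcohol, the acetal and the trisubstituted alkene are inert.

Step 13
Reactants: 14 hydroxy acid
Product: 15 methyl (1R,3aR,5S,7aS)-7a-hydroxy-5-(methoxymethoxy)-3,3,7-trimethyl-1,3,3a,4,5,7a-hexahydro-2-benzofuran-1-carboxylate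
Conditions: Me3SiCHN2, PhMe/MeOH, 0 °C
Reagents that add atoms: (trimethylsilyl)diazomethane, C[Si](C)(C)C=[N+]=[N-]
Why: Neutral methyl esterification that leaves the hydroxyl and the acetal untouched.

Step 14
Reactants: 15 methyl ester
Product: 17 methyl (1R,3aR,5S,7aS)-7-formyl-7a-hydroxy-5-(methoxymethoxy)-3,3-dimethyl-1,3,3a,4,5,7a-hexahydro-2-benzofuran-1-carboxylate, via allylic alcohol 16 (not isolated)
Conditions: SeO2 (cat.), t-BuOOH, CH2Cl2, rt; then Dess–Martin periodinane, NaHCO3, CH2Cl2
Reagents that add atoms: tert-butyl hydroperoxide, CC(C)(C)OO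
Why: Selenium dioxide ene reaction and [2,3]-shift oxidise the substituent on the more substituted alkene carbon, which here has only the methyl hydrogens to offer, and the crude alcohol is taken on to the enal. It is done before any prenyl group is present.

Step 15
Reactants: 17 enal
Product: 18 (1R,3aR,5S,7aS)-7a-hydroxy-1-(methoxycarbonyl)-5-(methoxymethoxy)-3,3-dimethyl-1,3,3a,4,5,7a-hexahydro-2-benzofuran-7-carboxylic acid
Conditions: NaClO2, NaH2PO4, 2-methylbut-2-ene, t-BuOH/H2O, rt
Reagents that add atoms: sodium chlorite, [Na+].[O-]Cl=O
Why: Pinnick oxidation of the enal; the result is a free enoic acid beside a methyl ester, the differentiation that steps 16 and 17 need.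

Step 16
Reactants: 18 acid ester; 19 prenyl bromide
Product: 20 (1R,3aR,5S,7aS)-7a-hydroxy-1-(methoxycarbonyl)-5-(methoxymethoxy)-3,3-dimethyl-1-(3-methylbut-2-en-1-yl)-1,3,3a,4,5,7a-hexahydro-2-benzofuran-7-carboxylic acid
Conditions: LiN(i-Pr)2 (3.2 equiv), THF/DMPU, −78 → −40 °C; 19, −78 °C; AcOH, −78 °C
Reagents that add atoms: none
Why: Fráter–Seebach alkylation of a beta-hydroxy ester polyanion: after carboxylate and alkoxide, the third equivalent removes the ester alpha hydrogen, far more acidic than the gamma hydrogen of a lithium carboxylate, and the alkoxide cannot be eliminated. The prenyl group should enter on the convex face where the hydrogen stood, because the concave face is covered by the carbocycle and its carboxylate; the ester therefore stays over the ring.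

Step 17
Reactants: 20 prenylated acid ester
Product: 21 (1R,3R,6R,7S)-7-hydroxy-1-(methoxymethoxy)-5,5-dimethyl-3-(3-methylbut-2-en-1-yl)-2-oxo-4-oxatricyclo[4.3.1.0(3,7)]dec-8-ene-8-carboxylic acid
Conditions: LiN(i-Pr)2 (3.5 equiv), THF/DMPU, −78 → 0 °C; AcOH, −78 °C
Reagents that add atoms: none
Why: Proposed new method: the third equivalent of base removes the gamma hydrogen of the lithium carboxylate to give a dienediolate whose gamma carbon lies 1,4 across the ring from the ester on the concave face, so C-acylation can only close the six-membered bridge (alpha attack would need a cyclobutanone), and because the dienediolate is far more basic than the methoxide it expels, the non-enolisable ketone cannot revert by retro-Claisen cleavage; the closest known reaction types are the Dieckmann condensation and the gamma-acylation of dienolates and unsaturated acid dianions by esters, and the bridgehead configuration follows from the cage whatever the carbinol configuration of 20.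

Step 18
Reactants: 21 cage acid MOM ether
Product: 22 (1R,3R,6R,7S)-1,7-dihydroxy-5,5-dimethyl-3-(3-methylbut-2-en-1-yl)-2-oxo-4-oxatricyclo[4.3.1.0(3,7)]dec-8-ene-8-carboxylic acid
Conditions: Me2BBr, CH2Cl2, −78 °C; aq. NaHCO3/THF
Reagents that add atoms: none
Why: Acetal cleavage by a bromoborane at low temperature, where the ring ether and the prenyl alkene are not attacked. Protic acid is avoided because the prenyl cation could be trapped by the neighbouring hydroxyl.

Step 19
Reactants: 23 2,6-dimethoxy-1,4-benzoquinone
Product: 24 2-hydroxy-6-methoxy-1,4-benzoquinone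
Conditions: NaOH (1.1 equiv), H2O/THF, 0 °C → rt; aq. HCl
Reagents that add atoms: sodium hydroxide, [Na+].[OH-]
Why: Addition–elimination hydrolysis of one vinylogous ester; the resulting hydroxyquinone anion is deactivated towards a second substitution.

Step 20
Reactants: 24 2-hydroxy-6-methoxy-1,4-benzoquinone; 25 3-methylbut-2-enal
Product: 26 7-methoxy-2,2-dimethyl-2H-chromene-5,8-dione
Conditions: ethylenediammonium diacetate (cat.), MeOH, rt
Reagents that add atoms: none
Why: Knoevenagel condensation at the only nucleophilic carbon of the hydroxyquinone, followed by oxa-6π electrocyclisation. Closure through the former hydroxyl oxygen gives the para-quinone, with the methoxy group beside the carbonyl that flanks the pyran oxygen.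

Step 21
Reactants: 26 methoxy pyranoquinone
Product: 27 7-hydroxy-2,2-dimethyl-2H-chromene-5,8-dione
Conditions: NaOH, H2O/THF, rt; aq. HCl
Reagents that add atoms: sodium hydroxide, [Na+].[OH-]
Why: Hydrolysis of the remaining vinylogous methyl ester by addition–elimination; acidification restores the chromene should the pyran have opened reversibly.

Step 22
Reactants: 27 hydroxy pyranoquinone; 19 prenyl bromide
Product: 28 7-hydroxy-2,2-dimethyl-6-(3-methylbut-2-en-1-yl)-2H-chromene-5,8-dione
Conditions: Et3N, NaI, DMSO, rt
Reagents that add atoms: none
Why: C-Alkylation of the ambident hydroxyquinone anion at the carbon between enol and carbonyl, as in the lapachol synthesis from lawsone. O-alkylation is the known competitor and is separated.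

Step 23
Reactants: 22 cage hydroxy acid; 28 prenyl hydroxyquinone
Product: 30 CNP0222516.1, via acyloxyquinone 29 (not isolated)
Conditions: DCC, DMAP (cat.), CH2Cl2, 0 °C → rt; then CSA (cat.), rt
Reagents that add atoms: none
Why: Steglich acylation of the acidic quinone hydroxyl gives the vinylogous anhydride 29; neither tertiary alcohol is acylated, and a beta-lactone at the bridgehead alkene is too strained. Acid then promotes 6-exo-trig addition of the C-7 hydroxyl to the acyloxy-bearing quinone carbon, the hetero-Michael ketalisation known for beta-oxygenated enones, and the enol ketonises to the prenyl methine. Both new centres arise under reversible conditions and should settle in the configuration assumed in the remark above.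

## Compound list

1 | (R)-(−)-carvone, (5R)-2-methyl-5-(prop-1-en-2-yl)cyclohex-2-en-1-one | CC1=CC[C@H](CC1=O)C(C)=C | starting material
2 | carvone hydrochloride, (5R)-5-(2-chloropropan-2-yl)-2-methylcyclohex-2-en-1-one | CC1=CC[C@H](CC1=O)C(C)(C)Cl | intermediate
3 | (1S,6R)-car-3-en-2-one, (1S,6R)-3,7,7-trimethylbicyclo[4.1.0]hept-3-en-2-one | CC1=CC[C@@H]2[C@@H](C2(C)C)C1=O | intermediate
4 | ethyl (trimethylsilyl)acetate | CCOC(=O)C[Si](C)(C)C | starting material
5 | ethyl (2E)-2-[(1S,6R)-3,7,7-trimethylbicyclo[4.1.0]hept-3-en-2-ylidene]acetate | CCOC(=O)/C=C1/C(C)=CC[C@@H]2[C@H]1C2(C)C | intermediate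
6 | (2E)-2-[(1S,6R)-3,7,7-trimethylbicyclo[4.1.0]hept-3-en-2-ylidene]ethan-1-ol | OC/C=C1/C(C)=CC[C@@H]2[C@H]1C2(C)C | intermediate
7 | (2E)-2-[(1S,6R)-3,7,7-trimethylbicyclo[4.1.0]hept-3-en-2-ylidene]ethyl 2,2-dimethylpropanoate | CC(C)(C)C(=O)OC/C=C1/C(C)=CC[C@@H]2[C@H]1C2(C)C | intermediate
8 | (2E)-2-[(1S,6R)-3,7,7-trimethyl-5-oxobicyclo[4.1.0]hept-3-en-2-ylidene]ethyl 2,2-dimethylpropanoate | CC(C)(C)C(=O)OC/C=C1/C(C)=CC(=O)[C@@H]2[C@H]1C2(C)C | intermediate
9 | carenone diol pivalate, (2S)-2-hydroxy-2-[(1S,2S,6R)-2-hydroxy-3,7,7-trimethyl-5-oxobicyclo[4.1.0]hept-3-en-2-yl]ethyl 2,2-dimethylpropanoate | CC1=CC(=O)[C@@H]2[C@@H](C2(C)C)[C@@]1(O)[C@@H](O)COC(=O)C(C)(C)C | intermediate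
10 | cis-fused tetrahydrofuran cyclohexenone, [(1S,3aR,7aS)-7a-hydroxy-3,3,7-trimethyl-5-oxo-1,3,3a,4,5,7a-hexahydro-2-benzofuran-1-yl]methyl 2,2-dimethylpropanoate | CC1=CC(=O)C[C@H]2C(C)(C)O[C@@H](COC(=O)C(C)(C)C)[C@@]12O | intermediate
11 | [(1S,3aR,5S,7aS)-5,7a-dihydroxy-3,3,7-trimethyl-1,3,3a,4,5,7a-hexahydro-2-benzofuran-1-yl]methyl 2,2-dimethylpropanoate | CC1=C[C@@H](O)C[C@H]2C(C)(C)O[C@@H](COC(=O)C(C)(C)C)[C@@]12O | intermediate
12 | [(1S,3aR,5S,7aS)-7a-hydroxy-5-(methoxymethoxy)-3,3,7-trimethyl-1,3,3a,4,5,7a-hexahydro-2-benzofuran-1-yl]methyl 2,2-dimethylpropanoate | CC1=C[C@@H](OCOC)C[C@H]2C(C)(C)O[C@@H](COC(=O)C(C)(C)C)[C@@]12O | intermediate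
13 | (1S,3aR,5S,7aS)-1-(hydroxymethyl)-5-(methoxymethoxy)-3,3,7-trimethyl-3,3a,4,5-tetrahydro-2-benzofuran-7a(1H)-ol | CC1=C[C@@H](OCOC)C[C@H]2C(C)(C)O[C@@H](CO)[C@@]12O | intermediate
14 | (1R,3aR,5S,7aS)-7a-hydroxy-5-(methoxymethoxy)-3,3,7-trimethyl-1,3,3a,4,5,7a-hexahydro-2-benzofuran-1-carboxylic acid | CC1=C[C@@H](OCOC)C[C@H]2C(C)(C)O[C@@H](C(O)=O)[C@@]12O | intermediate
15 | methyl (1R,3aR,5S,7aS)-7a-hydroxy-5-(methoxymethoxy)-3,3,7-trimethyl-1,3,3a,4,5,7a-hexahydro-2-benzofuran-1-carboxylate | CC1=C[C@@H](OCOC)C[C@H]2C(C)(C)O[C@@H](C(=O)OC)[C@@]12O | intermediate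
16 | methyl (1R,3aR,5S,7aS)-7a-hydroxy-7-(hydroxymethyl)-5-(methoxymethoxy)-3,3-dimethyl-1,3,3a,4,5,7a-hexahydro-2-benzofuran-1-carboxylate (not isolated) | OCC1=C[C@@H](OCOC)C[C@H]2C(C)(C)O[C@@H](C(=O)OC)[C@@]12O | intermediate
17 | methyl (1R,3aR,5S,7aS)-7-formyl-7a-hydroxy-5-(methoxymethoxy)-3,3-dimethyl-1,3,3a,4,5,7a-hexahydro-2-benzofuran-1-carboxylate | O=CC1=C[C@@H](OCOC)C[C@H]2C(C)(C)O[C@@H](C(=O)OC)[C@@]12O | intermediate
18 | (1R,3aR,5S,7aS)-7a-hydroxy-1-(methoxycarbonyl)-5-(methoxymethoxy)-3,3-dimethyl-1,3,3a,4,5,7a-hexahydro-2-benzofuran-7-carboxylic acid | OC(=O)C1=C[C@@H](OCOC)C[C@H]2C(C)(C)O[C@@H](C(=O)OC)[C@@]12O | intermediate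
19 | prenyl bromide, 1-bromo-3-methylbut-2-ene | CC(C)=CCBr | starting material
20 | (1R,3aR,5S,7aS)-7a-hydroxy-1-(methoxycarbonyl)-5-(methoxymethoxy)-3,3-dimethyl-1-(3-methylbut-2-en-1-yl)-1,3,3a,4,5,7a-hexahydro-2-benzofuran-7-carboxylic acid | OC(=O)C1=C[C@@H](OCOC)C[C@H]2C(C)(C)O[C@@](CC=C(C)C)(C(=O)OC)[C@@]12O | intermediate
21 | (1R,3R,6R,7S)-7-hydroxy-1-(methoxymethoxy)-5,5-dimethyl-3-(3-methylbut-2-en-1-yl)-2-oxo-4-oxatricyclo[4.3.1.0(3,7)]dec-8-ene-8-carboxylic acid | OC(=O)C1=C[C@]2(OCOC)C[C@H]3C(C)(C)O[C@@](CC=C(C)C)(C2=O)[C@@]13O | intermediate
22 | (1R,3R,6R,7S)-1,7-dihydroxy-5,5-dimethyl-3-(3-methylbut-2-en-1-yl)-2-oxo-4-oxatricyclo[4.3.1.0(3,7)]dec-8-ene-8-carboxylic acid | OC(=O)C1=C[C@]2(O)C[C@H]3C(C)(C)O[C@@](CC=C(C)C)(C2=O)[C@@]13O | intermediate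
23 | 2,6-dimethoxy-1,4-benzoquinone | COC1=CC(=O)C=C(OC)C1=O | starting material
24 | 2-hydroxy-6-methoxy-1,4-benzoquinone | COC1=CC(=O)C=C(O)C1=O | intermediate
25 | 3-methylbut-2-enal | CC(C)=CC=O | starting material
26 | 7-methoxy-2,2-dimethyl-2H-chromene-5,8-dione | COC1=CC(=O)C2=C(OC(C)(C)C=C2)C1=O | intermediate
27 | 7-hydroxy-2,2-dimethyl-2H-chromene-5,8-dione | OC1=CC(=O)C2=C(OC(C)(C)C=C2)C1=O | intermediate
28 | 7-hydroxy-2,2-dimethyl-6-(3-methylbut-2-en-1-yl)-2H-chromene-5,8-dione | CC(C)=CCC1=C(O)C(=O)C2=C(C=CC(C)(C)O2)C1=O | intermediate
29 | 2,2-dimethyl-6-(3-methylbut-2-en-1-yl)-5,8-dioxo-2H-chromen-7-yl ester of acid 22 (not isolated) | CC(C)=CCC1=C(OC(=O)C3=C[C@]4(O)C[C@H]5C(C)(C)O[C@@](CC=C(C)C)(C4=O)[C@@]35O)C(=O)C2=C(C=CC(C)(C)O2)C1=O | intermediate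
30 | CNP0222516.1 | CC(C)=CC[C@H]1C(=O)C2=C(OC(C)(C)C=C2)C(=O)[C@@]12OC(=O)C1=C[C@]3(O)C[C@H]4C(C)(C)O[C@@](CC=C(C)C)(C3=O)[C@@]14O2 | target

## Step count and least certain steps

Total step count: 23 (steps 1 to 18 for the cage acid, steps 19 to 22 for ring A, step 23 to join them).
Longest linear sequence: 19 steps (steps 1 to 18, then step 23).

**Step 17** (bears the label "Proposed new method:"). The trianion may stall before cyclisation, because the carbocycle must reach a boat before the gamma carbon can touch the ester. On warming, the lithium alkoxide beside the quaternary ester carbon may instead fragment by retro-aldol cleavage. The fallback uses known reactions only, sets out from 20 and returns at 21. LiBH4 in THF reduces the methyl ester but not the lithium carboxylate and gives hydroxy acid F1. Allyl bromide and KHCO3 in DMF esterify the carboxylate to allyl ester F2. Dess–Martin oxidation gives aldehyde F3. KN(SiMe3)2 at −78 °C then removes the gamma hydrogen of the enoate, and the dienolate adds to the neighbouring aldehyde in an intramolecular vinylogous aldol addition, which has no leaving group to return, giving bridged carbinol F4 (either carbinol epimer). A second Dess–Martin oxidation gives keto ester F5, and Pd(PPh3)4 with morpholine removes the allyl group to give 21.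

**Step 8** (key step). The external cyclopropane bond may not open under a mild Lewis acid. The pivaloyl group may shift to the secondary hydroxyl under acid and so remove the nucleophile. The tertiary allylic hydroxyl may be lost by ionisation. The fallback runs from 9 to 10 and separates ring opening from etherification. MgI2 in MeCN opens the cyclopropyl ketone by homoconjugate addition of iodide at the tertiary carbon, without free acid, to give tertiary iodide F6. AgOTf with 2,6-di-tert-butylpyridine in CH2Cl2 then ionises the iodide, and the secondary hydroxyl closes the tetrahydrofuran to give 10.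

**Step 16.** Facial selectivity may be poor: the lithium alkoxide aggregate sits on the convex face and may steer the bromide to the ring side. Some gamma-deprotonation of the carboxylate may also lead to premature, prenyl-free cyclisation. The fallback runs from 18 to 20 and replaces polyanion alkylation by a neutral radical C–C bond formation. The trianion of 18 is quenched with PhSeCl to give selenide F7 (either epimer, since the centre becomes a planar radical). Keck allylation with CH2=CHCH2SnBu3 and AIBN in benzene at 80 °C gives allyl compound F8, the captodative radical being attacked on the open convex face. Cross-metathesis with 2-methylbut-2-ene, using the second-generation Grubbs catalyst (H2IMes)(PCy3)Cl2Ru=CHPh, converts allyl into prenyl and gives 20.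

**Step 23.** The tertiary bridgehead hydroxyl may fail to add to the fully substituted quinone carbon, so that the sequence stops at 29 or 29 passes its acyl group to adventitious nucleophiles. The spiro centre may also form with low selectivity, because both faces of the quinone are open. The fallback sets out from 28 and 22 and returns at 30, making the ketal at a true ketone. N-Chlorosuccinimide chlorinates the nucleophilic carbon of 28 and gives chlorotrione F9, whose central carbonyl is locked as part of a vicinal tricarbonyl. CSA in benzene with azeotropic removal of water should then join F9 and 22 by ordinary dioxanone formation to chloro spiro ketal F10. Bu3SnH and AIBN remove the chlorine to give 30, the methine settling by enolisation.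

## Further compounds

F1 | step 17 | (1S,3aR,5S,7aS)-7a-hydroxy-1-(hydroxymethyl)-5-(methoxymethoxy)-3,3-dimethyl-1-(3-methylbut-2-en-1-yl)-1,3,3a,4,5,7a-hexahydro-2-benzofuran-7-carboxylic acid | OC(=O)C1=C[C@@H](OCOC)C[C@H]2C(C)(C)O[C@@](CC=C(C)C)(CO)[C@@]12O
F2 | step 17 | allyl ester of F1 | C=CCOC(=O)C1=C[C@@H](OCOC)C[C@H]2C(C)(C)O[C@@](CC=C(C)C)(CO)[C@@]12O
F3 | step 17 | allyl 1-formyl-7a-hydroxy-5-(methoxymethoxy)-3,3-dimethyl-1-(3-methylbut-2-en-1-yl)-hexahydro-2-benzofuran-7-carboxylate | C=CCOC(=O)C1=C[C@@H](OCOC)C[C@H]2C(C)(C)O[C@@](CC=C(C)C)(C=O)[C@@]12O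
F4 | step 17 | allyl 2,7-dihydroxy-1-(methoxymethoxy)-5,5-dimethyl-3-(3-methylbut-2-en-1-yl)-4-oxatricyclo[4.3.1.0(3,7)]dec-8-ene-8-carboxylate (carbinol epimers at C-2) | C=CCOC(=O)C1=C[C@]2(OCOC)C[C@H]3C(C)(C)O[C@@](CC=C(C)C)(C2O)[C@@]13O
F5 | step 17 | allyl ester of 21 | C=CCOC(=O)C1=C[C@]2(OCOC)C[C@H]3C(C)(C)O[C@@](CC=C(C)C)(C2=O)[C@@]13O
F6 | step 8 | (2S)-2-hydroxy-2-[(1S,6R)-1-hydroxy-6-(2-iodopropan-2-yl)-2-methyl-4-oxocyclohex-2-en-1-yl]ethyl 2,2-dimethylpropanoate | CC1=CC(=O)C[C@H]([C@@]1(O)[C@@H](O)COC(=O)C(C)(C)C)C(C)(C)I
F7 | step 16 | 7a-hydroxy-1-(methoxycarbonyl)-5-(methoxymethoxy)-3,3-dimethyl-1-(phenylselanyl)-hexahydro-2-benzofuran-7-carboxylic acid (both epimers at C-1) | OC(=O)C1=C[C@@H](OCOC)C[C@H]2C(C)(C)OC([Se]c3ccccc3)(C(=O)OC)[C@@]12O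
F8 | step 16 | (1R,3aR,5S,7aS)-1-allyl-7a-hydroxy-1-(methoxycarbonyl)-5-(methoxymethoxy)-3,3-dimethyl-1,3,3a,4,5,7a-hexahydro-2-benzofuran-7-carboxylic acid | OC(=O)C1=C[C@@H](OCOC)C[C@H]2C(C)(C)O[C@@](CC=C)(C(=O)OC)[C@@]12O
F9 | step 23 | 6-chloro-2,2-dimethyl-6-(3-methylbut-2-en-1-yl)-2H-chromene-5,7,8(6H)-trione (racemic) | CC(C)=CCC1(Cl)C(=O)C(=O)C2=C(C=CC(C)(C)O2)C1=O
F10 | step 23 | 6-chloro derivative of 30 at the ring A methine (both epimers at that carbon) | CC(C)=CCC1(Cl)C(=O)C2=C(OC(C)(C)C=C2)C(=O)[C@@]12OC(=O)C1=C[C@]3(O)C[C@H]4C(C)(C)O[C@@](CC=C(C)C)(C3=O)[C@@]14O2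
A1 | alternative 1 | caged dioxepinone aryl ester | CC(C)=CCc1c(O)c2C=CC(C)(C)Oc2c2OC(=O)C3=C[C@]4(O)C[C@H]5C(C)(C)O[C@@](CC=C(C)C)(C4=O)[C@@]35Oc12
A2 | alternative 1 | caged xanthone substrate | CC(C)=CCc1c(O)c2C=CC(C)(C)Oc2c2C(=O)C3=C[C@]4(O)C[C@H]5C(C)(C)O[C@@](CC=C(C)C)(C4=O)[C@@]35Oc12
A3 | alternative 2 | allyl cage hydroxy ester | COC(=O)C1=C[C@]3(O)C[C@H]4C(C)(C)O[C@@](CC=C)(C3=O)[C@@]14O
A4 | alternative 2 | methyl 5-allyl-3,5-dihydroxy-3-(3-methylbut-2-en-1-yl)-4,6-dioxocyclohex-1-ene-1-carboxylate | COC(=O)C1=C[C@](O)(CC=C(C)C)C(=O)[C@@](O)(CC=C)C1=O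
A5 | alternative 3 | cage alpha-ketol acetonide | CC1(C)OCC2=C[C@]3(O)C[C@H]4C(C)(C)O[C@@](CC=C(C)C)(C3=O)[C@@]24O1
A6 | alternative 3 | formyl enone acetonide | CC1(C)OCC2=CC(=O)C[C@H]3C(C)(C)O[C@@](CC=C(C)C)(C=O)[C@@]23O1
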